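**Retrosynthetic overview**
- The aryl ether C–O bond is made last by Mitsunobu alkylation of umbelliferone with a (2R,3S)-epoxy alcohol; the oxirane comes from Sharpless epoxidation of a Z-allylic alcohol.
- The Z-allylic alcohol and the γ-lactone come from a 4-methyl-5,6-dihydro-2-pyranone: the ring locks the cis alkene geometry, and ring opening, re-lactonization onto the other carboxyl and carboxyl reduction unmask it.
- Key step: ligand-controlled partial hydrogenation of a 6-substituted 4-methyl-2-pyranone breaks the pyranone's cyclic conjugation and sets the lactone CH–O center.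
- The tertiary carbinol and the full C10 chain come from an enantioselective vinylogous Mukaiyama aldol of the silyl trienol ether of 4,6-dimethyl-2-pyranone with methyl pyruvate.
- Ring order: pyranone (bought) → dihydropyranone → γ-butyrolactone → oxirane; the coumarin is bought.

Assumption: the facial sense of the two ligand-controlled steps (2 and 3) is taken from the parent reactions of methyl pyruvate and of 4,6-dimethyl-2-pyranone; if either is opposite on this substrate, the antipodal ligand is used.

**Route**

Step 1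
Reactants: 1 4,6-dimethyl-2H-pyran-2-one
Product: 2 trimethyl[(4-methyl-6-methylidene-6H-pyran-2-yl)oxy]silane
Conditions: LiN(iPr)2 (1.05 equiv) added to 1 + Me3SiCl (1.2 equiv), THF, −78 °C; concentrate, pentane, filter under argon, use crude
Reagents that add atoms: chlorotrimethylsilane, C[Si](C)(C)Cl
Why: Kinetic deprotonation with in situ O-silylation (vinylogous silyl ketene acetal formation) occurs at the 6-methyl group because only its anion is delocalized linearly over both ring double bonds onto the carbonyl oxygen, whereas the 4-methyl anion is only cross-conjugated; no stereocenter is formed.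

Step 2
Reactants: 2 trimethyl[(4-methyl-6-methylidene-6H-pyran-2-yl)oxy]silane; 3 methyl 2-oxopropanoate (methyl pyruvate)
Product: 5 methyl (2R)-2-hydroxy-2-methyl-3-(4-methyl-2-oxo-2H-pyran-6-yl)propanoate, via trimethylsilyl ether 4 (not isolated)
Conditions: Cu(OTf)2 (10 mol %), (R,R)-t-Bu-box (11 mol %), THF, −78 °C; then 1 M HCl, THF, rt
Reagents that add atoms: none
Why: Proposed new method: a catalytic enantioselective vinylogous Mukaiyama aldol in which the square-planar divalent copper–bis(oxazoline) complex chelates methyl pyruvate through both carbonyls, a tert-butyl group shields one ketone face, and the exocyclic CH2 terminus of 2 (the only site whose attack regenerates the aromatic pyranone) adds to the open face to set the tertiary carbinol as (R), after which silyl transfer gives 4 and acid frees 5; the closest known reaction type is the Cu(OTf)2–bis(oxazoline)-catalysed addition of enol silanes to pyruvate esters, where the (S,S) ligand gives the (S) carbinol with the same substituent priorities.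

Step 3
Reactants: 5 methyl (2R)-2-hydroxy-2-methyl-3-(4-methyl-2-oxo-2H-pyran-6-yl)propanoate
Product: 6 methyl (2R)-2-hydroxy-2-methyl-3-[(2S)-4-methyl-6-oxo-3,6-dihydro-2H-pyran-2-yl]propanoate
Conditions: Ru(OAc)2[(S)-MeO-BIPHEP] (1 mol %), HBF4·OEt2 (2 mol %), H2 (60 bar), i-PrOH, 60 °C
Reagents that add atoms: none
Why: Key step, a ligand-controlled asymmetric hydrogenation of a 2-pyranone, in which the cationic ruthenium–biaryl diphosphine catalyst saturates only the enol-ester-type C5=C6 bond and so breaks the cyclic 6π conjugation, the chiral pocket selects the ring face to set the new oxygen-bearing center as (S) independently of the remote carbinol, and the surviving conjugated C3=C4 bond stays locked cis in the ring, which fixes the later Z-alkene.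

Step 4
Reactants: 6 methyl (2R)-2-hydroxy-2-methyl-3-[(2S)-4-methyl-6-oxo-3,6-dihydro-2H-pyran-2-yl]propanoate
Product: 8 (2Z)-4-[(2S,4R)-4-hydroxy-4-methyl-5-oxooxolan-2-yl]-3-methylbut-2-enoic acid, via dilithium dicarboxylate 7 (not isolated)
Conditions: LiOH (3 equiv), THF/H2O, 0 °C to rt; then 2 M HCl to pH 1, rt, 3 h
Reagents that add atoms: lithium hydroxide, [Li+].[OH-]
Why: Saponification followed by acid-promoted lactonization (net translactonization) cleaves the methyl ester and the δ-lactone without touching either stereocenter or the alkene geometry, and on acidification the freed secondary hydroxyl closes onto the α-hydroxy carboxyl as the five-membered lactone, favoured over the six-membered conjugated one by ring size and by the fully substituted α-carbon, leaving the conjugated acid free.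

Step 5
Reactants: 8 (2Z)-4-[(2S,4R)-4-hydroxy-4-methyl-5-oxooxolan-2-yl]-3-methylbut-2-enoic acid
Product: 10 (3R,5S)-3-hydroxy-5-[(2Z)-4-hydroxy-2-methylbut-2-en-1-yl]-3-methyloxolan-2-one, via mixed anhydride 9 (not isolated)
Conditions: i-BuOCOCl (1.05 equiv), 4-methylmorpholine (1.05 equiv), THF, −15 °C; then NaBH4, H2O, 0 °C, 20 min
Reagents that add atoms: none
Why: Chemoselective carboxylic acid reduction through a mixed carbonic anhydride works because only the anhydride carbonyl of 9 is electrophilic enough for NaBH4 at 0 °C, so the γ-lactone, the tertiary alcohol and the Z-alkene are untouched and no stereocenter is affected.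

Step 6
Reactants: 10 (3R,5S)-3-hydroxy-5-[(2Z)-4-hydroxy-2-methylbut-2-en-1-yl]-3-methyloxolan-2-one
Product: 11 (3R,5R)-3-hydroxy-5-{[(2S,3R)-3-(hydroxymethyl)-2-methyloxiran-2-yl]methyl}-3-methyloxolan-2-one
Conditions: Ti(OiPr)4 (20 mol %), D-(−)-diethyl tartrate (24 mol %), t-BuOOH (2 equiv, decane), 4 Å MS, CH2Cl2, −25 °C
Reagents that add atoms: tert-butyl hydroperoxide, CC(C)(C)OO
Why: Sharpless asymmetric epoxidation, in which the allylic hydroxyl binds the titanium tartrate and the peroxide oxygen is delivered to one alkene face under reagent control (D-(−)-tartrate on a nerol-type Z-trisubstituted allylic alcohol gives the 2R,3S pattern counted from the carbinol carbon), the cis relation of the two CH2 groups on the oxirane coming from the Z-alkene. The lactone descriptor changes from 5S to 5R only through a priority change.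

Step 7
Reactants: 11 (3R,5R)-3-hydroxy-5-{[(2S,3R)-3-(hydroxymethyl)-2-methyloxiran-2-yl]methyl}-3-methyloxolan-2-one; 12 7-hydroxy-2H-chromen-2-one (umbelliferone)
Product: 13 (3R,5R)-3-hydroxy-3-methyl-5-{[(2S,3R)-2-methyl-3-{[(2-oxo-2H-chromen-7-yl)oxy]methyl}oxiran-2-yl]methyl}oxolan-2-one
Conditions: PPh3 (1.3 equiv), DIAD (1.3 equiv), THF, 0 °C to rt
Reagents that add atoms: none
Why: Mitsunobu etherification alkylates the acidic phenol (pKa about 7.8) with the activated primary epoxy alcohol at its CH2 carbon, which is not a stereocenter, so all four stereocenters are untouched and the unreactive tertiary alcohol needs no protection.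

**Compound list**

1 | 4,6-dimethyl-2H-pyran-2-one | Cc1cc(C)oc(=O)c1 | starting material
2 | trimethyl[(4-methyl-6-methylidene-6H-pyran-2-yl)oxy]silane | C=C1C=C(C)C=C(O[Si](C)(C)C)O1 | intermediate
3 | methyl 2-oxopropanoate (methyl pyruvate) | COC(=O)C(C)=O | starting material
4 | methyl (2R)-2-methyl-3-(4-methyl-2-oxo-2H-pyran-6-yl)-2-[(trimethylsilyl)oxy]propanoate | COC(=O)[C@](C)(O[Si](C)(C)C)Cc1cc(C)cc(=O)o1 | intermediate
5 | methyl (2R)-2-hydroxy-2-methyl-3-(4-methyl-2-oxo-2H-pyran-6-yl)propanoate | COC(=O)[C@](C)(O)Cc1cc(C)cc(=O)o1 | intermediate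
6 | methyl (2R)-2-hydroxy-2-methyl-3-[(2S)-4-methyl-6-oxo-3,6-dihydro-2H-pyran-2-yl]propanoate | COC(=O)[C@](C)(O)C[C@@H]1CC(C)=CC(=O)O1 | intermediate
7 | dilithium (2Z,5S,7R)-5,7-dihydroxy-3,7-dimethyloct-2-enedioate | [Li+].[Li+].[O-]C(=O)[C@](C)(O)C[C@@H](O)C/C(C)=C\C([O-])=O | intermediate
8 | (2Z)-4-[(2S,4R)-4-hydroxy-4-methyl-5-oxooxolan-2-yl]-3-methylbut-2-enoic acid | C[C@@]1(O)C[C@H](C/C(C)=C\C(=O)O)OC1=O | intermediate
9 | (2Z)-4-[(2S,4R)-4-hydroxy-4-methyl-5-oxooxolan-2-yl]-3-methylbut-2-enoic 2-methylpropyl carbonic anhydride | C[C@@]1(O)C[C@H](C/C(C)=C\C(=O)OC(=O)OCC(C)C)OC1=O | intermediate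
10 | (3R,5S)-3-hydroxy-5-[(2Z)-4-hydroxy-2-methylbut-2-en-1-yl]-3-methyloxolan-2-one | C[C@@]1(O)C[C@H](C/C(C)=C\CO)OC1=O | intermediate
11 | (3R,5R)-3-hydroxy-5-{[(2S,3R)-3-(hydroxymethyl)-2-methyloxiran-2-yl]methyl}-3-methyloxolan-2-one | C[C@@]1(O)C[C@H](C[C@]2(C)O[C@@H]2CO)OC1=O | intermediate
12 | 7-hydroxy-2H-chromen-2-one (umbelliferone) | Oc1ccc2ccc(=O)oc2c1 | starting material
13 | (3R,5R)-3-hydroxy-3-methyl-5-{[(2S,3R)-2-methyl-3-{[(2-oxo-2H-chromen-7-yl)oxy]methyl}oxiran-2-yl]methyl}oxolan-2-one | C[C@@]1(O)C[C@H](C[C@]2(C)O[C@@H]2COc2ccc3ccc(=O)oc3c2)OC1=O | target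

**Step count and risks**

Total steps: 7. Longest linear sequence: 7 (from 1). No protecting groups are used.

Step 2 (new nucleophile in the copper-catalysed pyruvate aldol; conversion, site selectivity or ee may fall short). The fallback replaces catalyst control by a covalent auxiliary; it sets out from 1 and comes back at 8. (+)-8-Phenylmenthol is esterified with pyruvic acid (DCC, DMAP) to (1S,2R,5S)-5-methyl-2-(2-phenylpropan-2-yl)cyclohexyl 2-oxopropanoate F1. The trienolate of 1 (LiN(iPr)2, THF, −78 °C, then MgBr2·OEt2) adds to the ketone face left open by the stacked phenyl group, the auxiliary hand being chosen by analogy with organomagnesium additions to α-keto esters of this auxiliary. This gives (1S,2R,5S)-5-methyl-2-(2-phenylpropan-2-yl)cyclohexyl (2R)-2-hydroxy-2-methyl-3-(4-methyl-2-oxo-2H-pyran-6-yl)propanoate F2. Hydrogenation as in step 3 gives (1S,2R,5S)-5-methyl-2-(2-phenylpropan-2-yl)cyclohexyl (2R)-2-hydroxy-2-methyl-3-[(2S)-4-methyl-6-oxo-3,6-dihydro-2H-pyran-2-yl]propanoate F3, and the step 4 conditions release the auxiliary and deliver 8.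

Step 3 (the hydroxy ester side chain may inhibit the ruthenium catalyst, or over-reduction or low face selectivity may occur). The fallback moves from catalyst control to substrate direction; it sets out from 5 and comes back at 6. Hydrogenation with [Ir(cod)(PCy3)(py)]PF6 (CH2Cl2, H2 1 atm) uses the tertiary hydroxyl to bind iridium and deliver hydrogen only to the neighbouring C5=C6 bond. It gives 6 together with its ring epimer methyl (2R)-2-hydroxy-2-methyl-3-[(2R)-4-methyl-6-oxo-3,6-dihydro-2H-pyran-2-yl]propanoate F4, which is removed by chromatography; the two are diastereomers because the carbinol is already fixed.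

Step 6 (the titanium Lewis acid may let the cis tertiary hydroxyl open the new oxirane at its tertiary carbon to a bridged ether, and Z-allylic alcohols can give lower ee). The fallback avoids the Lewis acid and reverses the order of the last two operations; it sets out from 10 and comes back at 13. Mitsunobu etherification of 10 with 12 (PPh3, DIAD, THF) gives 7-{[(2Z)-4-[(2S,4R)-4-hydroxy-4-methyl-5-oxooxolan-2-yl]-3-methylbut-2-en-1-yl]oxy}-2H-chromen-2-one F5. Reagent-controlled Shi epoxidation of its trisubstituted alkene (D-fructose-derived ketone, KHSO5, K2CO3 buffer, MeCN/dimethoxymethane/H2O, 0 °C, short reaction time) then gives 13 directly; the electron-poor coumarin alkene is not attacked by the dioxirane.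

**Further compounds**

F1 | step 2 | (1S,2R,5S)-5-methyl-2-(2-phenylpropan-2-yl)cyclohexyl 2-oxopropanoate | C[C@H]1CC[C@@H]([C@H](C1)OC(=O)C(C)=O)C(C)(C)c1ccccc1
F2 | step 2 | (1S,2R,5S)-5-methyl-2-(2-phenylpropan-2-yl)cyclohexyl (2R)-2-hydroxy-2-methyl-3-(4-methyl-2-oxo-2H-pyran-6-yl)propanoate | C[C@H]1CC[C@@H]([C@H](C1)OC(=O)[C@](C)(O)Cc1cc(C)cc(=O)o1)C(C)(C)c1ccccc1
F3 | step 2 | (1S,2R,5S)-5-methyl-2-(2-phenylpropan-2-yl)cyclohexyl (2R)-2-hydroxy-2-methyl-3-[(2S)-4-methyl-6-oxo-3,6-dihydro-2H-pyran-2-yl]propanoate | C[C@H]1CC[C@@H]([C@H](C1)OC(=O)[C@](C)(O)C[C@@H]2CC(C)=CC(=O)O2)C(C)(C)c1ccccc1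
F4 | step 3 | methyl (2R)-2-hydroxy-2-methyl-3-[(2R)-4-methyl-6-oxo-3,6-dihydro-2H-pyran-2-yl]propanoate | COC(=O)[C@](C)(O)C[C@H]1CC(C)=CC(=O)O1
F5 | step 6 | 7-{[(2Z)-4-[(2S,4R)-4-hydroxy-4-methyl-5-oxooxolan-2-yl]-3-methylbut-2-en-1-yl]oxy}-2H-chromen-2-one | C[C@@]1(O)C[C@H](C/C(C)=C\COc2ccc3ccc(=O)oc3c2)OC1=O
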